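**Retrosynthetic overview**
- Ring B is made last: the C5′–C6′ bond is closed by 6π electrocyclisation of a dienylketene released from a 4-alkenyl-4-siloxycyclobutenone, and the resulting arene is oxidised to the quinone.
- Enabling feature: in ring B the contiguous C2′(=O)–C3′(prenyl)–C4′(OH)–C5′(=O) unit has the oxygen pattern of a squaric ester with one alkoxy replaced by carbon, and C1′=C6′ is a 1,1-disubstituted vinyl group on C3 of ring C whose terminus C6′ is an unsubstituted CH.
- The cyclobutenone is assembled from three pieces: the chroman vinyllithium (Shapiro), di-tert-butyl squarate and allylmagnesium bromide (addition, then 1,3-carbonyl transposition).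
- Rings A and C: a coumarin from phloroglucinaldehyde; the C6 allyl group comes from Claisen rearrangement of the 5-O-allyl ether; C3 is set by dynamic kinetic resolution of the 3-acetyl-dihydrocoumarin; the lactone is opened and ring C reclosed as the pyran by Mitsunobu reaction.
- Ring order: A (starting material), C as lactone, C as pyran, B; both prenyl groups are finished late by double cross-metathesis of allyl groups, then the tert-butyl and silyl groups are removed.

Key step: step 14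

Assumption: in step 7 the (S,S)-catalyst is taken to give the (3R,1′S) hydroxy lactone; if the sense at C3 proves opposite, the (R,R)-catalyst is used instead, since the carbinol centre is erased in step 10.

Abbreviations: allyl = prop-2-en-1-yl; prenyl = 3-methylbut-2-en-1-yl; TIPS = triisopropylsilyl; TMS = trimethylsilyl; chroman = 3,4-dihydro-2H-chromene.

Step 1
Reactants: 1 2,4,6-trihydroxybenzaldehyde; 2 ethyl acetoacetate
Product: 3 3-acetyl-5,7-dihydroxy-2H-chromen-2-one
Conditions: piperidine (cat.), EtOH, reflux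
Reagents that add atoms: ethyl acetoacetate CCOC(=O)CC(C)=O
Why: Knoevenagel condensation followed by lactonisation of an ortho-hydroxyl onto the ester (coumarin synthesis) should give a single product because the two ortho-hydroxyls of 1 are equivalent; no stereocenter is formed.

Step 2
Reactants: 3 3-acetyl-5,7-dihydroxy-2H-chromen-2-one; 4 chlorotriisopropylsilane
Product: 5 3-acetyl-5-hydroxy-7-(TIPS-oxy)-2H-chromen-2-one
Conditions: TIPSCl (1.05 equiv), imidazole, DMF, 0 °C
Reagents that add atoms: chlorotriisopropylsilane CC(C)[Si](Cl)(C(C)C)C(C)C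
Why: Phenol silylation should occur at the 7-hydroxyl, the more acidic and less hindered one, because the 5-hydroxyl is shielded by the peri C4–H and the bulky silyl chloride is not used in excess.

Step 3
Reactants: 5 3-acetyl-5-hydroxy-7-(TIPS-oxy)-2H-chromen-2-one; 6 allyl bromide
Product: 7 3-acetyl-5-(allyloxy)-7-(TIPS-oxy)-2H-chromen-2-one
Conditions: K2CO3, acetone, 50 °C
Reagents that add atoms: allyl bromide C=CCBr
Why: Williamson etherification of the remaining 5-phenol under mild carbonate conditions that should leave the aryl silyl ether intact.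

Step 4
Reactants: 7 3-acetyl-5-(allyloxy)-7-(TIPS-oxy)-2H-chromen-2-one
Product: 8 3-acetyl-6-allyl-5-hydroxy-7-(TIPS-oxy)-2H-chromen-2-one
Conditions: N,N-diethylaniline, 190 °C
Reagents that add atoms: none
Why: Aromatic Claisen rearrangement ([3,3]-sigmatropic shift) can deliver the allyl group only to C6, because the other ortho position C4a is the ring fusion, and tautomerisation restores the 5-phenol.

Step 5
Reactants: 8 3-acetyl-6-allyl-5-hydroxy-7-(TIPS-oxy)-2H-chromen-2-one; 9 iodomethane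
Product: 10 3-acetyl-6-allyl-5-methoxy-7-(TIPS-oxy)-2H-chromen-2-one
Conditions: MeI, K2CO3, acetone, 40 °C
Reagents that add atoms: iodomethane CI
Why: Williamson methylation of the hindered 5-phenol fixes the 5-methoxy group of ring A.

Step 6
Reactants: 10 3-acetyl-6-allyl-5-methoxy-7-(TIPS-oxy)-2H-chromen-2-one
Product: 11 rac-3-acetyl-6-allyl-5-methoxy-7-(TIPS-oxy)chroman-2-one (C3 configurationally labile)
Conditions: Hantzsch ester (diethyl 2,6-dimethyl-1,4-dihydropyridine-3,5-dicarboxylate, 1.2 equiv), silica gel, PhMe, 80 °C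
Reagents that add atoms: none
Why: Conjugate transfer hydrogenation by the Hantzsch dihydropyridine should reduce only the doubly activated C3=C4 bond (alkylidene-1,3-dicarbonyl type) and leave the isolated allyl group; C3 forms racemic and stays labile through the enol.

Step 7
Reactants: 11 rac-3-acetyl-6-allyl-5-methoxy-7-(TIPS-oxy)chroman-2-one
Product: 12 (3R)-6-allyl-3-[(1S)-1-hydroxyethyl]-5-methoxy-7-(TIPS-oxy)chroman-2-one
Conditions: RuCl[(S,S)-TsDPEN](p-cymene) (2 mol%), HCO2H/Et3N (5:2), CH2Cl2, 30 °C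
Reagents that add atoms: none
Why: Noyori–Ikariya asymmetric transfer hydrogenation under dynamic kinetic resolution: C3 of the α-acyl lactone racemises through the enol faster than reduction, the catalyst sets the carbinol centre and selects the matching C3 epimer so both centres are fixed together, and the minor diastereomer is to be removed by chromatography so that C3 is carried on in one configuration.

Step 8
Reactants: 12 (3R)-6-allyl-3-[(1S)-1-hydroxyethyl]-5-methoxy-7-(TIPS-oxy)chroman-2-one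
Product: 13 (2S,3S)-2-{[3-allyl-6-hydroxy-2-methoxy-4-(TIPS-oxy)phenyl]methyl}butane-1,3-diol
Conditions: LiBH4, THF, 0 °C to rt
Reagents that add atoms: none
Why: Hydride reduction of the aryl lactone opens ring C to the primary alcohol and the phenol without touching the stereocenters, the alkene or the silyl ether.

Step 9
Reactants: 13 (2S,3S)-2-{[3-allyl-6-hydroxy-2-methoxy-4-(TIPS-oxy)phenyl]methyl}butane-1,3-diol
Product: 14 (1S)-1-[(3S)-6-allyl-5-methoxy-7-(TIPS-oxy)chroman-3-yl]ethan-1-ol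
Conditions: PPh3, DIAD, THF, 0 °C to rt
Reagents that add atoms: none
Why: Intramolecular Mitsunobu etherification: the primary alcohol is activated faster than the secondary one and the phenol closes the six-membered pyran ring by SN2 at CH2, so neither stereocenter is touched.

Step 10
Reactants: 14 (1S)-1-[(3S)-6-allyl-5-methoxy-7-(TIPS-oxy)chroman-3-yl]ethan-1-ol
Product: 15 1-[(3S)-6-allyl-5-methoxy-7-(TIPS-oxy)chroman-3-yl]ethan-1-one
Conditions: Dess–Martin periodinane, NaHCO3, CH2Cl2, 0 °C to rt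
Reagents that add atoms: none
Why: Dess–Martin oxidation under buffered, non-enolising conditions converts the carbinol to the methyl ketone while the adjacent C3 centre is kept.

Step 11
Reactants: 15 1-[(3S)-6-allyl-5-methoxy-7-(TIPS-oxy)chroman-3-yl]ethan-1-one; 16 2,4,6-triisopropylbenzenesulfonohydrazide
Product: 17 N′-{(1E)-1-[(3R)-6-allyl-5-methoxy-7-(TIPS-oxy)chroman-3-yl]ethylidene}-2,4,6-triisopropylbenzenesulfonohydrazide
Conditions: THF, rt
Reagents that add atoms: 2,4,6-triisopropylbenzenesulfonohydrazide CC(C)c1cc(C(C)C)c(S(=O)(=O)NN)c(C(C)C)c1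
Why: Condensation of the ketone with the arenesulfonyl hydrazide should give the (E)-hydrazone, with the sulfonamide anti to the branched chromanyl carbon, under neutral conditions that do not enolise C3.

Step 12
Reactants: 17 the (E)-hydrazone; 18 di-tert-butyl squarate (3,4-di-tert-butoxycyclobut-3-ene-1,2-dione); 19 chlorotrimethylsilane
Product: 22 4-{1-[(3R)-6-allyl-5-methoxy-7-(TIPS-oxy)chroman-3-yl]ethenyl}-2,3-di-tert-butoxy-4-(TMS-oxy)cyclobut-2-en-1-one (both epimers at C4), via vinyllithium 20 (not isolated), via lithium alkoxide 21 (not isolated)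
Conditions: n-BuLi (2.05 equiv), THF, −78 °C then 0 °C; cannulated into 18 (1.2 equiv), THF, −78 °C; then TMSCl, −78 to 0 °C
Reagents that add atoms: di-tert-butyl squarate CC(C)(C)OC1=C(OC(C)(C)C)C(=O)C1=O; chlorotrimethylsilane C[Si](C)(C)Cl
Why: Shapiro reaction: syn-directed deprotonation at the methyl group of the hydrazone dianion and loss of sulfinate and dinitrogen give the 1,1-disubstituted vinyllithium without touching C3–H, it adds 1,2 to one of the two equivalent squarate carbonyls and the alkoxide is silylated; the new carbinol centre forms unselectively and is destroyed in step 14.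

Step 13
Reactants: 22 the 2,3-di-tert-butoxy-4-siloxycyclobutenone; 23 allylmagnesium bromide
Product: 26 3-allyl-4-{1-[(3R)-6-allyl-5-methoxy-7-(TIPS-oxy)chroman-3-yl]ethenyl}-2-tert-butoxy-4-(TMS-oxy)cyclobut-2-en-1-one (both epimers at C4), via bromomagnesium alkoxide 24 (not isolated), via trifluoroacetate 25 (not isolated)
Conditions: allylmagnesium bromide (1.2 equiv), THF, −78 °C; then (CF3CO)2O (1.5 equiv), −78 to −20 °C; aq NaHCO3
Reagents that add atoms: allylmagnesium bromide C=CC[Mg]Br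
Why: 1,2-Addition of the allyl Grignard reagent to the remaining vinylogous ester carbonyl, trifluoroacetylation of the new alkoxide and ionisation assisted by the distal tert-butoxy group with loss of isobutene give the transposed enone (the 1,3-carbonyl transposition known for squarate adducts); the silylated carbinol cannot ionise, so the allyl group ends on the ring carbon next to it, and direct addition–elimination at the β-carbon would give the same product.

Step 14
Reactants: 26 the 3-allyl-2-tert-butoxy-4-siloxy-4-alkenylcyclobutenone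
Product: 30 3-allyl-2-tert-butoxy-5-[(3R)-6-allyl-5-methoxy-7-(TIPS-oxy)chroman-3-yl]cyclohexa-2,5-diene-1,4-dione, via dienylketene 27 (not isolated), via cyclohexadienone 28 (not isolated), via siloxyphenol 29 (not isolated)
Conditions: PhMe (0.01 M, degassed), 110 °C; then PhI(OAc)2 (1.1 equiv), MeCN/H2O, 0 °C
Reagents that add atoms: none
Why: Heating opens the cyclobutenone by conrotatory 4π electrocyclic ring opening in which the 4-siloxy donor rotates outward, so the alkenyl group turns inward and the (E)-dienylketene 27 has its ketene carbon C5′ next to the vinyl terminus C6′. Thermal disrotatory 6π electrocyclisation then forms the C5′–C6′ bond and ring B as cyclohexadienone 28, which tautomerises to arene 29, and PhI(OAc)2 oxidises the para-siloxyphenol to the quinone with loss of the silyl group. The closest precedent is the thermal ring expansion of 4-alkenyl-4-oxygenated cyclobutenones to hydroquinones and quinones (Moore–Liebeskind benzannulation). No stereocenter is created: the carbinol centre of 26 is destroyed, and C3, which is never ionised or deprotonated under neutral thermal conditions, should be retained. The substitution pattern of ring B is fixed by the cyclobutenone (carbonyl flanked by the tert-butoxy carbon and the carbinol, allyl on the carbon next to the carbinol), so C4′ receives the oxygen, C3′ the allyl group and C6′ stays CH; the selectivities needed are outward rotation of the siloxy group, secured by its donor character, and oxidation of ring B only, secured because ring A carries no free phenol.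

Step 15
Reactants: 30 the bis-allyl tert-butoxyquinone; 31 2-methylbut-2-ene
Product: 32 2-tert-butoxy-5-[(3R)-5-methoxy-6-prenyl-7-(TIPS-oxy)chroman-3-yl]-3-prenylcyclohexa-2,5-diene-1,4-dione
Conditions: RuCl2(=CHPh)(H2IMes)(PCy3) (second-generation Grubbs catalyst, 5 mol%), 2-methylbut-2-ene/CH2Cl2, 40 °C
Reagents that add atoms: 2-methylbut-2-ene CC=C(C)C
Why: Olefin cross-metathesis of both terminal allyl groups with the trisubstituted alkene used in large excess should convert them to prenyl groups with loss of propene, while the electron-poor quinone double bonds do not take part.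

Step 16
Reactants: 32 the bis-prenyl tert-butoxyquinone
Product: 33 2-hydroxy-5-[(3R)-5-methoxy-6-prenyl-7-(TIPS-oxy)chroman-3-yl]-3-prenylcyclohexa-2,5-diene-1,4-dione
Conditions: CF3CO2H (10 equiv), CH2Cl2, 0 °C, short reaction time
Reagents that add atoms: none
Why: Acidolysis of the tert-butyl vinylogous ester through the tert-butyl cation unveils the hydroxyquinone under brief, cold conditions, while the silyl ether still masks the ring A phenol so that the neighbouring prenyl group cannot cyclise onto it.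

Step 17
Reactants: 33 the hydroxyquinone silyl ether
Product: 34 2-hydroxy-5-[(3R)-7-hydroxy-5-methoxy-6-prenylchroman-3-yl]-3-prenylcyclohexa-2,5-diene-1,4-dione (target, CNP0148998.1)
Conditions: Bu4NF, AcOH (1:1), THF, 0 °C
Reagents that add atoms: none
Why: Fluoride-mediated cleavage of the aryl silyl ether, buffered with acetic acid to avoid phenoxide chemistry on the quinone, frees the 7-hydroxyl and should give the target with C3 unchanged.

**Compound list**
1 | 2,4,6-trihydroxybenzaldehyde | O=Cc1c(O)cc(O)cc1O | starting material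
2 | ethyl acetoacetate | CCOC(=O)CC(C)=O | starting material
3 | 3-acetyl-5,7-dihydroxy-2H-chromen-2-one | CC(=O)C1=Cc2c(O)cc(O)cc2OC1=O | intermediate
4 | chlorotriisopropylsilane | CC(C)[Si](Cl)(C(C)C)C(C)C | starting material
5 | 3-acetyl-5-hydroxy-7-(TIPS-oxy)-2H-chromen-2-one | CC(=O)C1=Cc2c(O)cc(O[Si](C(C)C)(C(C)C)C(C)C)cc2OC1=O | intermediate
6 | allyl bromide | C=CCBr | starting material
7 | 3-acetyl-5-(allyloxy)-7-(TIPS-oxy)-2H-chromen-2-one | CC(=O)C1=Cc2c(OCC=C)cc(O[Si](C(C)C)(C(C)C)C(C)C)cc2OC1=O | intermediate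
8 | 3-acetyl-6-allyl-5-hydroxy-7-(TIPS-oxy)-2H-chromen-2-one | CC(=O)C1=Cc2c(O)c(CC=C)c(O[Si](C(C)C)(C(C)C)C(C)C)cc2OC1=O | intermediate
9 | iodomethane | CI | starting material
10 | 3-acetyl-6-allyl-5-methoxy-7-(TIPS-oxy)-2H-chromen-2-one | CC(=O)C1=Cc2c(OC)c(CC=C)c(O[Si](C(C)C)(C(C)C)C(C)C)cc2OC1=O | intermediate
11 | rac-3-acetyl-6-allyl-5-methoxy-7-(TIPS-oxy)chroman-2-one (C3 labile) | CC(=O)C1Cc2c(OC)c(CC=C)c(O[Si](C(C)C)(C(C)C)C(C)C)cc2OC1=O | intermediate
12 | (3R)-6-allyl-3-[(1S)-1-hydroxyethyl]-5-methoxy-7-(TIPS-oxy)chroman-2-one | COc1c(CC=C)c(O[Si](C(C)C)(C(C)C)C(C)C)cc2c1C[C@H]([C@H](C)O)C(=O)O2 | intermediate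
13 | (2S,3S)-2-{[3-allyl-6-hydroxy-2-methoxy-4-(TIPS-oxy)phenyl]methyl}butane-1,3-diol | COc1c(CC=C)c(O[Si](C(C)C)(C(C)C)C(C)C)cc(O)c1C[C@H]([C@H](C)O)CO | intermediate
14 | (1S)-1-[(3S)-6-allyl-5-methoxy-7-(TIPS-oxy)chroman-3-yl]ethan-1-ol | COc1c(CC=C)c(O[Si](C(C)C)(C(C)C)C(C)C)cc2c1C[C@H]([C@H](C)O)CO2 | intermediate
15 | 1-[(3S)-6-allyl-5-methoxy-7-(TIPS-oxy)chroman-3-yl]ethan-1-one | COc1c(CC=C)c(O[Si](C(C)C)(C(C)C)C(C)C)cc2c1C[C@H](C(C)=O)CO2 | intermediate
16 | 2,4,6-triisopropylbenzenesulfonohydrazide | CC(C)c1cc(C(C)C)c(S(=O)(=O)NN)c(C(C)C)c1 | starting material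
17 | N′-{(1E)-1-[(3R)-6-allyl-5-methoxy-7-(TIPS-oxy)chroman-3-yl]ethylidene}-2,4,6-triisopropylbenzenesulfonohydrazide | COc1c(CC=C)c(O[Si](C(C)C)(C(C)C)C(C)C)cc2c1C[C@H](/C(C)=N/NS(=O)(=O)c3c(C(C)C)cc(C(C)C)cc3C(C)C)CO2 | intermediate
18 | di-tert-butyl squarate | CC(C)(C)OC1=C(OC(C)(C)C)C(=O)C1=O | starting material
19 | chlorotrimethylsilane | C[Si](C)(C)Cl | starting material
20 | {1-[(3R)-6-allyl-5-methoxy-7-(TIPS-oxy)chroman-3-yl]ethenyl}lithium | COc1c(CC=C)c(O[Si](C(C)C)(C(C)C)C(C)C)cc2c1C[C@H](C([Li])=C)CO2 | intermediate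
21 | lithium 1-{1-[(3R)-6-allyl-5-methoxy-7-(TIPS-oxy)chroman-3-yl]ethenyl}-2,3-di-tert-butoxy-4-oxocyclobut-2-en-1-olate (both epimers) | COc1c(CC=C)c(O[Si](C(C)C)(C(C)C)C(C)C)cc2c1C[C@H](C(=C)C3(O[Li])C(=O)C(OC(C)(C)C)=C3OC(C)(C)C)CO2 | intermediate
22 | 4-{1-[(3R)-6-allyl-5-methoxy-7-(TIPS-oxy)chroman-3-yl]ethenyl}-2,3-di-tert-butoxy-4-(TMS-oxy)cyclobut-2-en-1-one (both epimers) | COc1c(CC=C)c(O[Si](C(C)C)(C(C)C)C(C)C)cc2c1C[C@H](C(=C)C3(O[Si](C)(C)C)C(=O)C(OC(C)(C)C)=C3OC(C)(C)C)CO2 | intermediate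
23 | allylmagnesium bromide | C=CC[Mg]Br | starting material
24 | bromomagnesium 1-allyl-4-{1-[(3R)-6-allyl-5-methoxy-7-(TIPS-oxy)chroman-3-yl]ethenyl}-2,3-di-tert-butoxy-4-(TMS-oxy)cyclobut-2-en-1-olate (stereoisomer mixture at the ring carbinols) | COc1c(CC=C)c(O[Si](C(C)C)(C(C)C)C(C)C)cc2c1C[C@H](C(=C)C3(O[Si](C)(C)C)C(CC=C)(O[Mg]Br)C(OC(C)(C)C)=C3OC(C)(C)C)CO2 | intermediate
25 | 1-allyl-4-{1-[(3R)-6-allyl-5-methoxy-7-(TIPS-oxy)chroman-3-yl]ethenyl}-2,3-di-tert-butoxy-4-(TMS-oxy)cyclobut-2-en-1-yl trifluoroacetate (stereoisomer mixture at the ring carbinols) | COc1c(CC=C)c(O[Si](C(C)C)(C(C)C)C(C)C)cc2c1C[C@H](C(=C)C3(O[Si](C)(C)C)C(CC=C)(OC(=O)C(F)(F)F)C(OC(C)(C)C)=C3OC(C)(C)C)CO2 | intermediate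
26 | 3-allyl-4-{1-[(3R)-6-allyl-5-methoxy-7-(TIPS-oxy)chroman-3-yl]ethenyl}-2-tert-butoxy-4-(TMS-oxy)cyclobut-2-en-1-one (both epimers) | COc1c(CC=C)c(O[Si](C(C)C)(C(C)C)C(C)C)cc2c1C[C@H](C(=C)C3(O[Si](C)(C)C)C(=O)C(OC(C)(C)C)=C3CC=C)CO2 | intermediate
27 | (3E)-3-allyl-2-tert-butoxy-5-[(3R)-6-allyl-5-methoxy-7-(TIPS-oxy)chroman-3-yl]-4-(TMS-oxy)hexa-1,3,5-trien-1-one | COc1c(CC=C)c(O[Si](C(C)C)(C(C)C)C(C)C)cc2c1C[C@H](C(=C)/C(O[Si](C)(C)C)=C(CC=C)\C(OC(C)(C)C)=C=O)CO2 | intermediate
28 | 3-allyl-2-tert-butoxy-5-[(3R)-6-allyl-5-methoxy-7-(TIPS-oxy)chroman-3-yl]-4-(TMS-oxy)cyclohexa-2,4-dien-1-one | COc1c(CC=C)c(O[Si](C(C)C)(C(C)C)C(C)C)cc2c1C[C@H](C3=C(O[Si](C)(C)C)C(CC=C)=C(OC(C)(C)C)C(=O)C3)CO2 | intermediate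
29 | 3-allyl-2-tert-butoxy-5-[(3R)-6-allyl-5-methoxy-7-(TIPS-oxy)chroman-3-yl]-4-(TMS-oxy)phenol | COc1c(CC=C)c(O[Si](C(C)C)(C(C)C)C(C)C)cc2c1C[C@H](c3cc(O)c(OC(C)(C)C)c(CC=C)c3O[Si](C)(C)C)CO2 | intermediate
30 | 3-allyl-2-tert-butoxy-5-[(3R)-6-allyl-5-methoxy-7-(TIPS-oxy)chroman-3-yl]cyclohexa-2,5-diene-1,4-dione | COc1c(CC=C)c(O[Si](C(C)C)(C(C)C)C(C)C)cc2c1C[C@H](C3=CC(=O)C(OC(C)(C)C)=C(CC=C)C3=O)CO2 | intermediate
31 | 2-methylbut-2-ene | CC=C(C)C | starting material
32 | 2-tert-butoxy-5-[(3R)-5-methoxy-6-prenyl-7-(TIPS-oxy)chroman-3-yl]-3-prenylcyclohexa-2,5-diene-1,4-dione | COc1c(CC=C(C)C)c(O[Si](C(C)C)(C(C)C)C(C)C)cc2c1C[C@H](C3=CC(=O)C(OC(C)(C)C)=C(CC=C(C)C)C3=O)CO2 | intermediate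
33 | 2-hydroxy-5-[(3R)-5-methoxy-6-prenyl-7-(TIPS-oxy)chroman-3-yl]-3-prenylcyclohexa-2,5-diene-1,4-dione | COc1c(CC=C(C)C)c(O[Si](C(C)C)(C(C)C)C(C)C)cc2c1C[C@H](C3=CC(=O)C(O)=C(CC=C(C)C)C3=O)CO2 | intermediate
34 | 2-hydroxy-5-[(3R)-7-hydroxy-5-methoxy-6-prenylchroman-3-yl]-3-prenylcyclohexa-2,5-diene-1,4-dione | COc1c(CC=C(C)C)c(O)cc2c1C[C@H](C1=CC(=O)C(O)=C(CC=C(C)C)C1=O)CO2 | target

Total step count: 17. Longest linear sequence: 17 steps (1 to 34).

**Steps most likely to fail**

Step 7. The dynamic kinetic resolution may give poor diastereoselection or the catalyst may discriminate the two C3 epimers too weakly, so that C3 is carried on as a mixture after the carbinol is oxidised. The fallback is resolution by diastereomer separation and enzymatic acylation; it sets out from 11 and comes back at 14. Reduction of 11 with excess LiBH4 in THF reduces ketone and lactone together to 2-{[3-allyl-6-hydroxy-2-methoxy-4-(TIPS-oxy)phenyl]methyl}butane-1,3-diol as a stereoisomer mixture F1. Mitsunobu closure (PPh3, DIAD) gives 1-[6-allyl-5-methoxy-7-(TIPS-oxy)chroman-3-yl]ethan-1-ol as a stereoisomer mixture F2, from which the racemic (1S*,3S*) pair is separated on silica. Immobilised lipase B from Candida antarctica with vinyl acetate in MTBE at 30 °C should acylate the (1R)-configured enantiomer (Kazlauskas rule) to (1R)-1-[(3R)-6-allyl-5-methoxy-7-(TIPS-oxy)chroman-3-yl]ethyl acetate F3, leaving the (1S,3S)-alcohol 14 unreacted.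

Step 13. The magnesium alkoxide may undergo charge-accelerated ring opening, the silyl ether may be lost so that the alkenyl-bearing carbinol ionises instead, or the strained enone may not survive the acylation. The fallback installs the C3′ allyl group after ring B is formed; it sets out from 22 and comes back at 33. Reduction of 22 with LiAlH(O-t-Bu)3 at −78 °C and the same (CF3CO)2O transposition gives 4-{1-[(3R)-6-allyl-5-methoxy-7-(TIPS-oxy)chroman-3-yl]ethenyl}-2-tert-butoxy-4-(TMS-oxy)cyclobut-2-en-1-one F4. Thermolysis and PhI(OAc)2 oxidation as in step 14 give 2-tert-butoxy-5-[(3R)-6-allyl-5-methoxy-7-(TIPS-oxy)chroman-3-yl]cyclohexa-2,5-diene-1,4-dione F5. CF3CO2H gives 2-hydroxy-5-[(3R)-6-allyl-5-methoxy-7-(TIPS-oxy)chroman-3-yl]cyclohexa-2,5-diene-1,4-dione F6. Allyl bromide 6 with K2CO3 gives 2-(allyloxy)-5-[(3R)-6-allyl-5-methoxy-7-(TIPS-oxy)chroman-3-yl]cyclohexa-2,5-diene-1,4-dione F7. Heating in PhMe at 110 °C effects Claisen rearrangement to C3′, the only carbon ortho to the vinylogous ester oxygen, giving 3-allyl-2-hydroxy-5-[(3R)-6-allyl-5-methoxy-7-(TIPS-oxy)chroman-3-yl]cyclohexa-2,5-diene-1,4-dione F8. Cross-metathesis with 31 under the conditions of step 15 then gives 33.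

Step 12. Partial epimerisation of C3 during hydrazone formation or dianion generation, or metalation of ring A or of the benzylic allyl position while the Shapiro mixture is warmed, may erode the vinyllithium. The fallback generates the same vinyllithium entirely at −78 °C; it sets out from 15 and comes back at 20. Kinetic enolisation of 15 at the methyl group with KN(SiMe3)2 and PhNTf2 at −78 °C gives 1-[(3S)-6-allyl-5-methoxy-7-(TIPS-oxy)chroman-3-yl]ethenyl trifluoromethanesulfonate F9. Stannylation with Me3SnSnMe3, Pd(PPh3)4 (zerovalent palladium) and LiCl in THF at 60 °C gives {1-[(3S)-6-allyl-5-methoxy-7-(TIPS-oxy)chroman-3-yl]ethenyl}trimethylstannane F10. Tin–lithium exchange with MeLi at −78 °C then gives 20, which is added to 18 and silylated as in step 12.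

**Further compounds**
F1 | step 7 | 2-{[3-allyl-6-hydroxy-2-methoxy-4-(TIPS-oxy)phenyl]methyl}butane-1,3-diol (stereoisomer mixture) | COc1c(CC=C)c(O[Si](C(C)C)(C(C)C)C(C)C)cc(O)c1CC(C(C)O)CO
F2 | step 7 | 1-[6-allyl-5-methoxy-7-(TIPS-oxy)chroman-3-yl]ethan-1-ol (stereoisomer mixture) | COc1c(CC=C)c(O[Si](C(C)C)(C(C)C)C(C)C)cc2c1CC(C(C)O)CO2
F3 | step 7 | (1R)-1-[(3R)-6-allyl-5-methoxy-7-(TIPS-oxy)chroman-3-yl]ethyl acetate | COc1c(CC=C)c(O[Si](C(C)C)(C(C)C)C(C)C)cc2c1C[C@@H]([C@@H](C)OC(C)=O)CO2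
F4 | step 13 | 4-{1-[(3R)-6-allyl-5-methoxy-7-(TIPS-oxy)chroman-3-yl]ethenyl}-2-tert-butoxy-4-(TMS-oxy)cyclobut-2-en-1-one (both epimers) | COc1c(CC=C)c(O[Si](C(C)C)(C(C)C)C(C)C)cc2c1C[C@H](C(=C)C3(O[Si](C)(C)C)C(=O)C(OC(C)(C)C)=C3)CO2
F5 | step 13 | 2-tert-butoxy-5-[(3R)-6-allyl-5-methoxy-7-(TIPS-oxy)chroman-3-yl]cyclohexa-2,5-diene-1,4-dione | COc1c(CC=C)c(O[Si](C(C)C)(C(C)C)C(C)C)cc2c1C[C@H](C3=CC(=O)C(OC(C)(C)C)=CC3=O)CO2
F6 | step 13 | 2-hydroxy-5-[(3R)-6-allyl-5-methoxy-7-(TIPS-oxy)chroman-3-yl]cyclohexa-2,5-diene-1,4-dione | COc1c(CC=C)c(O[Si](C(C)C)(C(C)C)C(C)C)cc2c1C[C@H](C3=CC(=O)C(O)=CC3=O)CO2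
F7 | step 13 | 2-(allyloxy)-5-[(3R)-6-allyl-5-methoxy-7-(TIPS-oxy)chroman-3-yl]cyclohexa-2,5-diene-1,4-dione | COc1c(CC=C)c(O[Si](C(C)C)(C(C)C)C(C)C)cc2c1C[C@H](C3=CC(=O)C(OCC=C)=CC3=O)CO2
F8 | step 13 | 3-allyl-2-hydroxy-5-[(3R)-6-allyl-5-methoxy-7-(TIPS-oxy)chroman-3-yl]cyclohexa-2,5-diene-1,4-dione | COc1c(CC=C)c(O[Si](C(C)C)(C(C)C)C(C)C)cc2c1C[C@H](C3=CC(=O)C(O)=C(CC=C)C3=O)CO2
F9 | step 12 | 1-[(3S)-6-allyl-5-methoxy-7-(TIPS-oxy)chroman-3-yl]ethenyl trifluoromethanesulfonate | COc1c(CC=C)c(O[Si](C(C)C)(C(C)C)C(C)C)cc2c1C[C@H](C(=C)OS(=O)(=O)C(F)(F)F)CO2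
F10 | step 12 | {1-[(3S)-6-allyl-5-methoxy-7-(TIPS-oxy)chroman-3-yl]ethenyl}trimethylstannane | COc1c(CC=C)c(O[Si](C(C)C)(C(C)C)C(C)C)cc2c1C[C@H](C(=C)[Sn](C)(C)C)CO2
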